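**Retrosynthetic overview**

- Numbering: ring A = C1–C5 and C10 (C3 methyl, C4 exocyclic methylene); ring B = C5–C10 (C7=C8, C8 methyl, C9 carrying benzylic C11, C10 methyl). β is the face of the C10 methyl.
- Feature: in ring B the tertiary C9 and the quaternary C10 lie next to the C7=C8 alkene, so C9–C10 and C7=C8 are the new σ and π bonds of a [3,3] shift. Ring B is therefore made first, by Ireland–Claisen contraction of a δ-lactone (C1 carbonyl, ring oxygen on C7) that carries the (E)-arylbutenyl group on C7.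
- Lactone: C6–C7 aldol of a C2–C6 methyl ketone (C3/C4 from crotylboration of ethyl glyoxylate) with the aryl enal C7–C11, phosphonoacetate olefination C5=C10, hydride to C5, methyl to C10.
- Ring A second: C1 acid to vinyl, ring-closing metathesis C1=C2, hydrogenation. Then C4 ketone to methylene, side chain to acetic acid, hydroquinone freed last.

Key step: step 16

Assumption: the C4 carbinol configuration is immaterial because C4 ends as an sp2 carbon; the 4R isomer from the anti crotylation is carried as a triethylsilyl ether, which can be cleaved in the presence of the primary triisopropylsilyl ether.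

Abbreviations: Ar = 2,5-dimethoxy-4-[2-(triisopropylsilyloxy)ethyl]phenyl; Ipc = isopinocampheyl derived from α-pinene.

**Route**

Step 1
Reactants: 1 2,5-dimethoxyphenylacetic acid
Product: 2 2-(2,5-dimethoxyphenyl)ethanol
Conditions: LiAlH4, THF, 0 °C → reflux
Reagents that add atoms: none
Why: LiAlH4 reduction of a carboxylic acid to the primary alcohol, with the aryl methyl ethers inert.

Step 2
Reactants: 2 2-(2,5-dimethoxyphenyl)ethanol
Product: 3 [2-(2,5-dimethoxyphenyl)ethoxy]triisopropylsilane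
Conditions: i-Pr3SiCl, imidazole, DMF, rt
Reagents that add atoms: chlorotriisopropylsilane CC(C)[Si](Cl)(C(C)C)C(C)C
Why: Imidazole-promoted silylation of a primary alcohol gives a robust ether that should survive organolithium, hydride and enolate chemistry until step 25.

Step 3
Reactants: 3 [2-(2,5-dimethoxyphenyl)ethoxy]triisopropylsilane
Product: 4 [2-(4-bromo-2,5-dimethoxyphenyl)ethoxy]triisopropylsilane
Conditions: N-bromosuccinimide, MeCN, 0 °C → rt
Reagents that add atoms: N-bromosuccinimide O=C1CCC(=O)N1Br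
Why: Electrophilic aromatic bromination should occur para to the alkyl chain and ortho to a methoxy group, the most activated and least hindered free position.

Step 4
Reactants: 4 [2-(4-bromo-2,5-dimethoxyphenyl)ethoxy]triisopropylsilane; 5 prenyl bromide (1-bromo-3-methylbut-2-ene)
Product: 7 {2-[2,5-dimethoxy-4-(3-methylbut-2-en-1-yl)phenyl]ethoxy}triisopropylsilane, via aryllithium 6 (not isolated)
Conditions: n-BuLi, THF, −78 °C; CuBr·SMe2 (10 mol %), then 5, −78 → 0 °C
Reagents that add atoms: none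
Why: Bromine–lithium exchange followed by copper-catalysed SN2 allylation, in which copper suppresses attack at the tertiary allyl terminus.

Step 5
Reactants: 7 {2-[2,5-dimethoxy-4-(3-methylbut-2-en-1-yl)phenyl]ethoxy}triisopropylsilane
Product: 8 (2E)-4-Ar-2-methylbut-2-en-1-ol
Conditions: SeO2 (cat.), t-BuOOH, CH2Cl2, rt
Reagents that add atoms: tert-butyl hydroperoxide CC(C)(C)OO
Why: Selenium dioxide allylic oxidation (ene reaction then [2,3] shift) attacks the E methyl at the more substituted alkene terminus, which fixes the E geometry of the later C8=C9 bond and should leave the benzylic C11 methylene.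

Step 6
Reactants: 8 (2E)-4-Ar-2-methylbut-2-en-1-ol
Product: 9 (2E)-4-Ar-2-methylbut-2-enal
Conditions: MnO2, CH2Cl2, rt
Reagents that add atoms: none
Why: MnO2 oxidises allylic alcohols selectively without E/Z isomerisation, and any enal already formed in step 5 converges here.

Step 7
Reactants: 10 ethyl glyoxylate (freshly distilled); 11 (E)-crotylboronic acid pinacol ester
Product: 13 ethyl (2R,3R)-2-hydroxy-3-methylpent-4-enoate, via pinacol borate ester 12 (not isolated)
Conditions: (R)-TRIP [(R)-3,3'-bis(2,4,6-triisopropylphenyl)-1,1'-binaphthyl-2,2'-diyl hydrogen phosphate] (5 mol %), 4 Å MS, toluene, −30 °C; aq. work-up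
Reagents that add atoms: none
Why: Chiral phosphoric acid-catalysed crotylboration through a chair Zimmerman–Traxler transition state, in which the E boronate gives the anti pair and the catalyst enantiomer is the one expected to give R carbinols from aldehydes whose substituent outranks the new allyl carbon; the centre made here beside the vinyl group is C3 of the target.

Step 8
Reactants: 13 ethyl (2R,3R)-2-hydroxy-3-methylpent-4-enoate
Product: 14 ethyl (2R,3R)-3-methyl-2-(triethylsilyloxy)pent-4-enoate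
Conditions: Et3SiCl, imidazole, CH2Cl2, 0 °C → rt
Reagents that add atoms: chlorotriethylsilane CC[Si](Cl)(CC)CC
Why: Imidazole-promoted silylation of the secondary alcohol, which protects the future C4 oxygen through the enolate steps.

Step 9
Reactants: 14 ethyl (2R,3R)-3-methyl-2-(triethylsilyloxy)pent-4-enoate
Product: 15 (2R,3R)-N-methoxy-N,3-dimethyl-2-(triethylsilyloxy)pent-4-enamide
Conditions: MeNHOMe·HCl, i-PrMgCl, THF, −20 °C
Reagents that add atoms: N,O-dimethylhydroxylamine hydrochloride CNOC.Cl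
Why: Weinreb amide formation from the ester with the magnesium amide at low temperature, conditions that should not epimerise the α-silyloxy centre.

Step 10
Reactants: 15 (2R,3R)-N-methoxy-N,3-dimethyl-2-(triethylsilyloxy)pent-4-enamide
Product: 16 (3R,4R)-4-methyl-3-(triethylsilyloxy)hex-5-en-2-one
Conditions: MeMgBr, THF, 0 °C
Reagents that add atoms: methylmagnesium bromide C[Mg]Br
Why: Grignard addition to a Weinreb amide stops at the chelated tetrahedral adduct, so the methyl ketone (C5 carbonyl, C6 methyl) should form without over-addition.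

Step 11
Reactants: 16 (3R,4R)-4-methyl-3-(triethylsilyloxy)hex-5-en-2-one; 9 (2E)-4-Ar-2-methylbut-2-enal
Product: 19 (3R,4R,7R,8E)-10-Ar-7-hydroxy-3,8-dimethyl-4-(triethylsilyloxy)deca-1,8-dien-5-one, via boron enolate 17 (not isolated), via boron aldolate 18 (not isolated)
Conditions: Ipc2BCl (enantiomer selected for the 7R product), Et3N, Et2O, 0 °C; 9, −78 → −20 °C; then MeOH, pH 7 buffer, H2O2, 0 °C
Reagents that add atoms: none
Why: Ipc2BCl-mediated boron aldol of a methyl ketone, in which the methyl-side enol borinate adds to the enal through a cyclic transition state and the Ipc ligands of the chosen reagent enantiomer are expected to select the Re face to give the 7R carbinol, the α-silyloxy centre exerting only weak 1,4-induction.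

Step 12
Reactants: 19 (3R,4R,7R,8E)-10-Ar-7-hydroxy-3,8-dimethyl-4-(triethylsilyloxy)deca-1,8-dien-5-one; 20 diethylphosphonoacetic acid
Product: 21 (3R,4R,7R,8E)-10-Ar-3,8-dimethyl-5-oxo-4-(triethylsilyloxy)deca-1,8-dien-7-yl 2-(diethoxyphosphoryl)acetate
Conditions: N,N'-dicyclohexylcarbodiimide, 4-(dimethylamino)pyridine (cat.), CH2Cl2, 0 °C → rt
Reagents that add atoms: none
Why: Steglich esterification of the secondary allylic alcohol under neutral carbodiimide activation, which should avoid retro-aldol cleavage or dehydration of the β-hydroxy ketone.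

Step 13
Reactants: 21 (3R,4R,7R,8E)-10-Ar-3,8-dimethyl-5-oxo-4-(triethylsilyloxy)deca-1,8-dien-7-yl 2-(diethoxyphosphoryl)acetate
Product: 22 (6R)-6-[(2E)-4-Ar-but-2-en-2-yl]-4-[(1R,2R)-2-methyl-1-(triethylsilyloxy)but-3-en-1-yl]-5,6-dihydro-2H-pyran-2-one
Conditions: LiCl, i-Pr2NEt, MeCN, rt
Reagents that add atoms: none
Why: Intramolecular Horner–Wadsworth–Emmons olefination under mild lithium-chelate conditions, in which the phosphonoacetate anion adds to the C5 ketone and closes the six-membered unsaturated lactone (C5=C10).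

Step 14
Reactants: 22 (6R)-6-[(2E)-4-Ar-but-2-en-2-yl]-4-[(1R,2R)-2-methyl-1-(triethylsilyloxy)but-3-en-1-yl]-5,6-dihydro-2H-pyran-2-one
Product: 23 (4R,6R)-6-[(2E)-4-Ar-but-2-en-2-yl]-4-[(1S,2R)-2-methyl-1-(triethylsilyloxy)but-3-en-1-yl]tetrahydro-2H-pyran-2-one (cis-4,6; side chain spatially unchanged, its first descriptor changes only by the priority rules)
Conditions: Cu(OAc)2·H2O (5 mol %), 1,2-bis(diphenylphosphino)benzene (5 mol %), (EtO)2MeSiH, t-BuOH, toluene, 0 °C → rt
Reagents that add atoms: none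
Why: Copper hydride conjugate reduction of an unsaturated lactone, in which hydride should add to C5 of the half-chair on the face anti to the pseudo-equatorial C7 alkenyl group, placing the C5 side chain cis to it while the isolated alkenes stay untouched.

Step 15
Reactants: 23 (4R,6R)-6-[(2E)-4-Ar-but-2-en-2-yl]-4-[(1S,2R)-2-methyl-1-(triethylsilyloxy)but-3-en-1-yl]tetrahydro-2H-pyran-2-one
Product: 25 (3S,4R,6R)-6-[(2E)-4-Ar-but-2-en-2-yl]-3-methyl-4-[(1R,2R)-2-methyl-1-(triethylsilyloxy)but-3-en-1-yl]tetrahydro-2H-pyran-2-one, via lithium enolate 24 (not isolated)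
Conditions: LiN(i-Pr)2, THF, −78 °C; MeI, −78 → −40 °C
Reagents that add atoms: iodomethane CI
Why: Kinetic lactone enolate alkylation, in which iodomethane should enter trans to the C5 side chain; because C10 becomes planar again in step 16, either C10 epimer can be used.

Step 16
Reactants: 25 (3S,4R,6R)-6-[(2E)-4-Ar-but-2-en-2-yl]-3-methyl-4-[(1R,2R)-2-methyl-1-(triethylsilyloxy)but-3-en-1-yl]tetrahydro-2H-pyran-2-one
Product: 28 (1R,2R,6R)-2-(Ar-methyl)-1,3-dimethyl-6-[(1R,2R)-2-methyl-1-(triethylsilyloxy)but-3-en-1-yl]cyclohex-3-ene-1-carboxylic acid, via silyl ketene acetal 26 (not isolated), via trimethylsilyl ester 27 (not isolated)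
Conditions: LiN(i-Pr)2, Me3SiCl–Et3N, THF, −78 °C → rt; toluene, 110 °C; then K2CO3, MeOH/H2O, work-up at pH 5
Reagents that add atoms: none
Why: LiN(i-Pr)2 removes the C10 proton and Me3SiCl traps the enolate as the cyclic silyl ketene acetal 26, in which C10 is planar; on heating, a concerted suprafacial [3,3] shift (Ireland–Claisen rearrangement in its lactone ring-contraction form) makes C9–C10 while the lactone C7–O bond breaks and the π bond moves to C7=C8. Ring B (C5–C10) closes in a pericyclic mode as a six-membered carbocycle, because the four-atom lactone tether C10–C5–C6–C7 is kept and the C8–C9 unit is inserted; the six-membered lactone allows only a boat-like transition state shaped like bicyclo[2.2.2]octane. C10 is controlled by the C7 carbinol centre, since the alkenyl group can reach C10 only across the lactone face on which it stands; this is also the face of the C5 side chain, so the C10 methyl ends cis to the C5 side chain. C9 is controlled by the E geometry of the C8=C9 bond within the boat array, which places C11 trans to the C10 methyl and cis to the carboxyl group. The step needs enolisation at C10 only (the sole α-position) and chirality transfer without ionisation of the allylic C7–O bond, which the amine-buffered, non-acidic silyl ketene acetal conditions should secure.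

Step 17
Reactants: 28 (1R,2R,6R)-2-(Ar-methyl)-1,3-dimethyl-6-[(1R,2R)-2-methyl-1-(triethylsilyloxy)but-3-en-1-yl]cyclohex-3-ene-1-carboxylic acid
Product: 29 [(1R,2R,6R)-2-(Ar-methyl)-1,3-dimethyl-6-[(1R,2R)-2-methyl-1-(triethylsilyloxy)but-3-en-1-yl]cyclohex-3-en-1-yl]methanol
Conditions: LiAlH4, THF, 0 → 60 °C
Reagents that add atoms: none
Why: LiAlH4 reduction of the hindered neopentyl acid to the primary alcohol, with silyl ethers and alkenes inert.

Step 18
Reactants: 29 [(1R,2R,6R)-2-(Ar-methyl)-1,3-dimethyl-6-[(1R,2R)-2-methyl-1-(triethylsilyloxy)but-3-en-1-yl]cyclohex-3-en-1-yl]methanol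
Product: 30 (1R,2R,6R)-2-(Ar-methyl)-1,3-dimethyl-6-[(1R,2R)-2-methyl-1-(triethylsilyloxy)but-3-en-1-yl]cyclohex-3-ene-1-carbaldehyde
Conditions: Dess–Martin periodinane, NaHCO3, CH2Cl2, 0 °C → rt
Reagents that add atoms: none
Why: Dess–Martin oxidation to an aldehyde that has no α-hydrogen and so cannot epimerise.

Step 19
Reactants: 30 (1R,2R,6R)-2-(Ar-methyl)-1,3-dimethyl-6-[(1R,2R)-2-methyl-1-(triethylsilyloxy)but-3-en-1-yl]cyclohex-3-ene-1-carbaldehyde
Product: 31 the C1 vinyl compound: 30 with CHO replaced by CH=CH2 (all centres unchanged)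
Conditions: Ph3PCH3Br, KN(SiMe3)2, THF, 0 °C → rt
Reagents that add atoms: methyltriphenylphosphonium bromide C[P+](c1ccccc1)(c1ccccc1)c1ccccc1.[Br-]
Why: Wittig methylenation with the small unstabilised ylide, which should tolerate the neopentyl aldehyde and turns C1 into a vinyl carbon.

Step 20
Reactants: 31 the C1 vinyl compound
Product: 32 trans-fused bicyclic 1,7-diene: C1=C2 and C7=C8, 3α-methyl, 4α-OSiEt3, 5α-H, 8-methyl, 9α-CH2Ar, 10β-methyl
Conditions: second-generation Grubbs catalyst (5 mol %), 1,4-benzoquinone (10 mol %), toluene, 80 °C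
Reagents that add atoms: none
Why: Ring-closing metathesis of the 1,7-diene closes ring A as a cyclohexene (C1=C2) with loss of ethene; the C1 and C4 chains are trans-diequatorial on ring B, which allows the trans ring fusion, and the trisubstituted C7=C8 bond should not be engaged.

Step 21
Reactants: 32 trans-fused bicyclic 1,7-diene
Product: 33 trans-fused 7-ene: 3α-methyl, 4α-OSiEt3, 5α-H, 8-methyl, 9α-CH2Ar, 10β-methyl
Conditions: H2 (4 atm), RhCl(PPh3)3 (10 mol %), benzene/EtOH, rt
Reagents that add atoms: none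
Why: Homogeneous hydrogenation with RhCl(PPh3)3 depends strongly on alkene substitution, so the cis-disubstituted C1=C2 bond should be reduced and the trisubstituted C7=C8 bond kept.

Step 22
Reactants: 33 trans-fused 7-ene with 4α-OSiEt3
Product: 34 the 4α-alcohol: 3α-methyl, 4α-OH, 5α-H, 9α-CH2Ar, 10β-methyl, C7=C8
Conditions: HF·pyridine, pyridine, THF, 0 °C → rt
Reagents that add atoms: none
Why: Buffered HF·pyridine should cleave the triethylsilyl ether much faster than the primary triisopropylsilyl ether.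

Step 23
Reactants: 34 the 4α-alcohol
Product: 35 the C4 ketone: 3α-methyl, 5α-H, 9α-CH2Ar, 10β-methyl, C7=C8
Conditions: Dess–Martin periodinane, NaHCO3, CH2Cl2, 0 °C → rt
Reagents that add atoms: none
Why: Buffered Dess–Martin oxidation is neither basic nor strongly acidic, so the axial C3 methyl and the trans fusion at C5 should be kept; the ketone is used at once.

Step 24
Reactants: 35 the C4 ketone
Product: 36 the 4-methylene compound: 3α-methyl, 4-CH2=, 5α-H, 9α-CH2Ar, 10β-methyl, C7=C8
Conditions: Zn, CH2Br2, TiCl4, THF/CH2Cl2, 0 °C → rt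
Reagents that add atoms: dibromomethane BrCBr
Why: Takai–Lombardo methylenation, in which the non-basic gem-dizinc reagent activated by TiCl4 adds to the hindered C4 ketone and eliminates without enolisation.

Step 25
Reactants: 36 the 4-methylene compound
Product: 37 the primary alcohol: 36 with CH2CH2OH in place of CH2CH2OSi(i-Pr)3
Conditions: Bu4NF, THF, rt
Reagents that add atoms: none
Why: Fluoride cleavage of the silyl ether under conditions that do not touch the two alkenes.

Step 26
Reactants: 37 the primary alcohol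
Product: 38 the arylacetaldehyde: 37 with CH2CHO in place of CH2CH2OH
Conditions: Dess–Martin periodinane, NaHCO3, CH2Cl2, 0 °C; used crude
Reagents that add atoms: none
Why: Dess–Martin oxidation of the primary alcohol to the aldehyde without over-oxidation.

Step 27
Reactants: 38 the arylacetaldehyde
Product: 39 the arylacetic acid dimethyl ether: 38 with CH2CO2H in place of CH2CHO
Conditions: NaClO2, NaH2PO4, 2-methyl-2-butene, t-BuOH/H2O, 0 °C → rt
Reagents that add atoms: sodium chlorite [Na+].[O-]Cl=O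
Why: Pinnick oxidation, in which 2-methyl-2-butene scavenges hypochlorite and so protects the two alkenes and the electron-rich arene.

Step 28
Reactants: 39 the arylacetic acid dimethyl ether
Product: 40 CNP0137474.1, 2-{2,5-dihydroxy-4-[(3α,8,10β-trimethyl-4-methylene-5α-H-7-en-9α-yl)methyl]phenyl}acetic acid, (3R,5S,9R,10R)
Conditions: NaSEt (excess), DMF, 140 °C, degassed; then dilute HCl to pH 3 under argon, 0 °C
Reagents that add atoms: none
Why: SN2 demethylation of both aryl methyl ethers by thiolate under non-acidic conditions, so the exocyclic alkene should not isomerise and the hydroquinone acid should not lactonise, the carboxylate being inert.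

**Compound list**

1 | 2,5-dimethoxyphenylacetic acid | COc1ccc(OC)c(CC(=O)O)c1 | starting material
2 | 2-(2,5-dimethoxyphenyl)ethanol | COc1ccc(OC)c(CCO)c1 | intermediate
3 | [2-(2,5-dimethoxyphenyl)ethoxy]triisopropylsilane | COc1ccc(OC)c(CCO[Si](C(C)C)(C(C)C)C(C)C)c1 | intermediate
4 | [2-(4-bromo-2,5-dimethoxyphenyl)ethoxy]triisopropylsilane | COc1cc(CCO[Si](C(C)C)(C(C)C)C(C)C)c(OC)cc1Br | intermediate
5 | prenyl bromide | CC(C)=CCBr | starting material
6 | aryllithium Ar–Li | [Li]c1cc(OC)c(CCO[Si](C(C)C)(C(C)C)C(C)C)cc1OC | intermediate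
7 | {2-[2,5-dimethoxy-4-(3-methylbut-2-en-1-yl)phenyl]ethoxy}triisopropylsilane | CC(C)=CCc1cc(OC)c(CCO[Si](C(C)C)(C(C)C)C(C)C)cc1OC | intermediate
8 | (2E)-4-Ar-2-methylbut-2-en-1-ol | OC/C(C)=C/Cc1cc(OC)c(CCO[Si](C(C)C)(C(C)C)C(C)C)cc1OC | intermediate
9 | (2E)-4-Ar-2-methylbut-2-enal | O=C/C(C)=C/Cc1cc(OC)c(CCO[Si](C(C)C)(C(C)C)C(C)C)cc1OC | intermediate
10 | ethyl glyoxylate | CCOC(=O)C=O | starting material
11 | (E)-crotylboronic acid pinacol ester | C/C=C/CB1OC(C)(C)C(C)(C)O1 | starting material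
12 | ethyl (2R,3R)-3-methyl-2-(4,4,5,5-tetramethyl-1,3,2-dioxaborolan-2-yloxy)pent-4-enoate | CCOC(=O)[C@H](OB1OC(C)(C)C(C)(C)O1)[C@H](C)C=C | intermediate
13 | ethyl (2R,3R)-2-hydroxy-3-methylpent-4-enoate | CCOC(=O)[C@H](O)[C@H](C)C=C | intermediate
14 | ethyl (2R,3R)-3-methyl-2-(triethylsilyloxy)pent-4-enoate | CCOC(=O)[C@H](O[Si](CC)(CC)CC)[C@H](C)C=C | intermediate
15 | (2R,3R)-N-methoxy-N,3-dimethyl-2-(triethylsilyloxy)pent-4-enamide | CON(C)C(=O)[C@H](O[Si](CC)(CC)CC)[C@H](C)C=C | intermediate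
16 | (3R,4R)-4-methyl-3-(triethylsilyloxy)hex-5-en-2-one | CC(=O)[C@H](O[Si](CC)(CC)CC)[C@H](C)C=C | intermediate
17 | enol diisopinocampheylborinate of 16 (boron on the C5 oxygen, C5=C6; hand of the Ipc groups not drawn here or in 18) | C=C(OB(C1CC2CC(C1C)C2(C)C)C1CC2CC(C1C)C2(C)C)[C@H](O[Si](CC)(CC)CC)[C@H](C)C=C | intermediate
18 | diisopinocampheylborinate of 19 (boron on the C7 oxygen) | O=C(C[C@@H](OB(C1CC2CC(C1C)C2(C)C)C1CC2CC(C1C)C2(C)C)/C(C)=C/Cc1cc(OC)c(CCO[Si](C(C)C)(C(C)C)C(C)C)cc1OC)[C@H](O[Si](CC)(CC)CC)[C@H](C)C=C | intermediate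
19 | (3R,4R,7R,8E)-10-Ar-7-hydroxy-3,8-dimethyl-4-(triethylsilyloxy)deca-1,8-dien-5-one | O=C(C[C@@H](O)/C(C)=C/Cc1cc(OC)c(CCO[Si](C(C)C)(C(C)C)C(C)C)cc1OC)[C@H](O[Si](CC)(CC)CC)[C@H](C)C=C | intermediate
20 | diethylphosphonoacetic acid | CCOP(=O)(CC(=O)O)OCC | starting material
21 | (3R,4R,7R,8E)-10-Ar-3,8-dimethyl-5-oxo-4-(triethylsilyloxy)deca-1,8-dien-7-yl 2-(diethoxyphosphoryl)acetate | O=C(C[C@@H](OC(=O)CP(=O)(OCC)OCC)/C(C)=C/Cc1cc(OC)c(CCO[Si](C(C)C)(C(C)C)C(C)C)cc1OC)[C@H](O[Si](CC)(CC)CC)[C@H](C)C=C | intermediate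
22 | (6R)-6-[(2E)-4-Ar-but-2-en-2-yl]-4-[(1R,2R)-2-methyl-1-(triethylsilyloxy)but-3-en-1-yl]-5,6-dihydro-2H-pyran-2-one | O=C1O[C@@H](/C(C)=C/Cc2cc(OC)c(CCO[Si](C(C)C)(C(C)C)C(C)C)cc2OC)CC([C@H](O[Si](CC)(CC)CC)[C@H](C)C=C)=C1 | intermediate
23 | (4R,6R)-6-[(2E)-4-Ar-but-2-en-2-yl]-4-[(1S,2R)-2-methyl-1-(triethylsilyloxy)but-3-en-1-yl]tetrahydro-2H-pyran-2-one | O=C1O[C@@H](/C(C)=C/Cc2cc(OC)c(CCO[Si](C(C)C)(C(C)C)C(C)C)cc2OC)C[C@@H]([C@H](O[Si](CC)(CC)CC)[C@H](C)C=C)C1 | intermediate
24 | lithium enolate of 23 (C1=C10) | [Li]OC1=C[C@H]([C@H](O[Si](CC)(CC)CC)[C@H](C)C=C)C[C@H](/C(C)=C/Cc2cc(OC)c(CCO[Si](C(C)C)(C(C)C)C(C)C)cc2OC)O1 | intermediate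
25 | (3S,4R,6R)-6-[(2E)-4-Ar-but-2-en-2-yl]-3-methyl-4-[(1R,2R)-2-methyl-1-(triethylsilyloxy)but-3-en-1-yl]tetrahydro-2H-pyran-2-one (key-step precursor) | O=C1O[C@@H](/C(C)=C/Cc2cc(OC)c(CCO[Si](C(C)C)(C(C)C)C(C)C)cc2OC)C[C@@H]([C@H](O[Si](CC)(CC)CC)[C@H](C)C=C)[C@@H]1C | intermediate
26 | cyclic trimethylsilyl ketene acetal of 25 (C1=C10, OSiMe3 on C1) | C[Si](C)(C)OC1=C(C)[C@H]([C@H](O[Si](CC)(CC)CC)[C@H](C)C=C)C[C@H](/C(C)=C/Cc2cc(OC)c(CCO[Si](C(C)C)(C(C)C)C(C)C)cc2OC)O1 | intermediate
27 | trimethylsilyl ester of 28 | C[Si](C)(C)OC(=O)[C@]1(C)[C@H](Cc2cc(OC)c(CCO[Si](C(C)C)(C(C)C)C(C)C)cc2OC)C(C)=CC[C@H]1[C@H](O[Si](CC)(CC)CC)[C@H](C)C=C | intermediate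
28 | (1R,2R,6R)-2-(Ar-methyl)-1,3-dimethyl-6-[(1R,2R)-2-methyl-1-(triethylsilyloxy)but-3-en-1-yl]cyclohex-3-ene-1-carboxylic acid (key-step product) | OC(=O)[C@]1(C)[C@H](Cc2cc(OC)c(CCO[Si](C(C)C)(C(C)C)C(C)C)cc2OC)C(C)=CC[C@H]1[C@H](O[Si](CC)(CC)CC)[C@H](C)C=C | intermediate
29 | C1 primary alcohol (28 with CH2OH in place of CO2H) | OC[C@]1(C)[C@H](Cc2cc(OC)c(CCO[Si](C(C)C)(C(C)C)C(C)C)cc2OC)C(C)=CC[C@H]1[C@H](O[Si](CC)(CC)CC)[C@H](C)C=C | intermediate
30 | C1 aldehyde (28 with CHO in place of CO2H) | O=C[C@]1(C)[C@H](Cc2cc(OC)c(CCO[Si](C(C)C)(C(C)C)C(C)C)cc2OC)C(C)=CC[C@H]1[C@H](O[Si](CC)(CC)CC)[C@H](C)C=C | intermediate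
31 | C1 vinyl compound (28 with CH=CH2 in place of CO2H) | C=C[C@]1(C)[C@H](Cc2cc(OC)c(CCO[Si](C(C)C)(C(C)C)C(C)C)cc2OC)C(C)=CC[C@H]1[C@H](O[Si](CC)(CC)CC)[C@H](C)C=C | intermediate
32 | trans-fused 1,7-diene: 3α-methyl, 4α-OSiEt3, 5α-H, 8-methyl, 9α-CH2Ar, 10β-methyl | C[C@@H]1C=C[C@]2(C)[C@H](Cc3cc(OC)c(CCO[Si](C(C)C)(C(C)C)C(C)C)cc3OC)C(C)=CC[C@H]2[C@@H]1O[Si](CC)(CC)CC | intermediate
33 | trans-fused 7-ene: 3α-methyl, 4α-OSiEt3, 5α-H, 8-methyl, 9α-CH2Ar, 10β-methyl | C[C@@H]1CC[C@]2(C)[C@H](Cc3cc(OC)c(CCO[Si](C(C)C)(C(C)C)C(C)C)cc3OC)C(C)=CC[C@H]2[C@@H]1O[Si](CC)(CC)CC | intermediate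
34 | 4α-alcohol of 33 | C[C@@H]1CC[C@]2(C)[C@H](Cc3cc(OC)c(CCO[Si](C(C)C)(C(C)C)C(C)C)cc3OC)C(C)=CC[C@H]2[C@@H]1O | intermediate
35 | C4 ketone: 3α-methyl, 5α-H, 9α-CH2Ar, 10β-methyl, C7=C8 | C[C@@H]1CC[C@]2(C)[C@H](Cc3cc(OC)c(CCO[Si](C(C)C)(C(C)C)C(C)C)cc3OC)C(C)=CC[C@H]2C1=O | intermediate
36 | 4-methylene compound with CH2CH2OSi(i-Pr)3 side chain | C[C@@H]1CC[C@]2(C)[C@H](Cc3cc(OC)c(CCO[Si](C(C)C)(C(C)C)C(C)C)cc3OC)C(C)=CC[C@H]2C1=C | intermediate
37 | 4-methylene compound with CH2CH2OH side chain | C[C@@H]1CC[C@]2(C)[C@H](Cc3cc(OC)c(CCO)cc3OC)C(C)=CC[C@H]2C1=C | intermediate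
38 | 4-methylene compound with CH2CHO side chain | C[C@@H]1CC[C@]2(C)[C@H](Cc3cc(OC)c(CC=O)cc3OC)C(C)=CC[C@H]2C1=C | intermediate
39 | 4-methylene compound with CH2CO2H side chain (hydroquinone dimethyl ether of the target) | C[C@@H]1CC[C@]2(C)[C@H](Cc3cc(OC)c(CC(=O)O)cc3OC)C(C)=CC[C@H]2C1=C | intermediate
40 | CNP0137474.1, (3R,5S,9R,10R) | C=C1[C@H](C)CC[C@]2(C)[C@H](Cc3cc(O)c(CC(=O)O)cc3O)C(C)=CC[C@@H]12 | target

**Step count and risks**

Total step count: 28. Longest linear sequence: 24 steps (steps 1–6, then 11–28).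

Steps most likely to fail:

1. Step 16. The boat-shaped transition state is strained and sterically loaded (fully substituted C10, trisubstituted alkene). Loss of the silyl group back to lactone, C-silylation or fragmentation of the silyl ketene acetal may therefore outrun the [3,3] shift. The fallback sets out from 9 and 14 and comes back at 30; it builds ring B by an intermolecular Diels–Alder reaction. Enal 9 is methylenated (Ph3P=CH2, THF) to the diene (3E)-5-Ar-3-methylpenta-1,3-diene F1. Ester 14 is reduced (i-Bu2AlH, CH2Cl2, −78 °C) to (2R,3R)-3-methyl-2-(triethylsilyloxy)pent-4-enal F2, which Ph3P=C(CH3)CHO (toluene, 80 °C) extends to (2E,4R,5R)-2,5-dimethyl-4-(triethylsilyloxy)hepta-2,6-dienal F3. Cycloaddition of F1 to F3 promoted by Me2AlCl (CH2Cl2, −78 → −20 °C), in the ortho orientation with the formyl group endo, forms C9–C10 and C5–C6 and should give aldehyde 30 directly. The E dienophile puts the C5 chain cis to the C10 methyl, the E diene with endo formyl puts C11 trans to it, and the C4 silyloxy centre selects the face.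

2. Step 13. Deprotonation at C6 and β-elimination of the phosphonoacetate (leading to a C5 dienone conjugated with C8=C9) may compete with the slow olefination of the hindered C5 ketone. The fallback sets out from 19 and comes back at 22. Aldol 19 is acylated with bromoacetyl bromide and pyridine (CH2Cl2, −20 °C) to the C7 bromoacetate F4. SmI2 (THF, −78 °C) then effects an intramolecular Reformatsky addition to C5 under non-basic conditions to give the β-hydroxy lactone F5. Burgess reagent (benzene, 50 °C) dehydrates the tertiary alcohol into conjugation and gives 22.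

3. Step 24. Methylenation of the doubly flanked C4 ketone may be slow, so that enolisation moves the axial C3 methyl to the equatorial position or inverts C5 before the carbonyl is consumed. The fallback sets out from 35 and comes back at 36. Me3SiCH2Li with CeCl3 (THF, −78 °C), a weakly basic organocerium reagent, adds to the C4 ketone to give the 4β-hydroxy-4α-(trimethylsilylmethyl) adduct F6. KH (THF, 0 °C) then completes the Peterson olefination to 36, after the epimerisable carbonyl is gone.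

Further compounds
F1 | step 16 | (3E)-5-Ar-3-methylpenta-1,3-diene | C=C/C(C)=C/Cc1cc(OC)c(CCO[Si](C(C)C)(C(C)C)C(C)C)cc1OC
F2 | step 16 | (2R,3R)-3-methyl-2-(triethylsilyloxy)pent-4-enal | O=C[C@H](O[Si](CC)(CC)CC)[C@H](C)C=C
F3 | step 16 | (2E,4R,5R)-2,5-dimethyl-4-(triethylsilyloxy)hepta-2,6-dienal | O=C/C(C)=C/[C@H](O[Si](CC)(CC)CC)[C@H](C)C=C
F4 | step 13 | C7 bromoacetate of 19 | O=C(C[C@@H](OC(=O)CBr)/C(C)=C/Cc1cc(OC)c(CCO[Si](C(C)C)(C(C)C)C(C)C)cc1OC)[C@H](O[Si](CC)(CC)CC)[C@H](C)C=C
F5 | step 13 | (4S,6R)-4-hydroxy lactone: 23 with OH in place of H on C5 | O=C1O[C@@H](/C(C)=C/Cc2cc(OC)c(CCO[Si](C(C)C)(C(C)C)C(C)C)cc2OC)C[C@@](O)([C@H](O[Si](CC)(CC)CC)[C@H](C)C=C)C1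
F6 | step 24 | 4β-hydroxy-4α-(trimethylsilylmethyl) adduct of 35 | C[C@@H]1CC[C@]2(C)[C@H](Cc3cc(OC)c(CCO[Si](C(C)C)(C(C)C)C(C)C)cc3OC)C(C)=CC[C@H]2[C@]1(O)C[Si](C)(C)C
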